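**Retrosynthetic overview**

1. Last disconnection: the A-ring epoxide (C2–C3), installed by nucleophilic epoxidation of the enone anti to the pseudoaxial C4–O(aryl) bond of the finished bis-ketal.
2. Key disconnection: both ketal C–O bonds at C4, back to an open 5-substituted juglone (A) that carries on C5 the tertiary carbinol C4' of an epoxy-tetralindiol (B). Forward, one oxidation closes the oxa-five ring (C4, C4a, C5, C4', O) by hemiketalization and then the 1,3-dioxin ring by aryl C–O bond formation at C5'.
3. Enabling feature: in ring B the phenol O–H on C8' is para to the unsubstituted C5', both ortho positions are blocked (C7'–Cl and the ring fusion C8a'), and C5' is peri to C4'. Two-electron oxidation of this phenol makes C5' electrophilic exactly where the hemiketal O–H on C4 is held by the five-membered lactol.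
4. C5–C4' bond: an aryllithium (A half) adds to an enantioenriched 2,3-epoxynaphthalene-1,4-dione (B half); both halves come from one naphthol made from 5,8-dimethoxy-1-tetralone.
5. Stereochemistry and ring order: one catalytic event (phase-transfer asymmetric epoxidation, C2'/C3') is relayed to C4' (addition anti to the epoxide), C1' (directed hydride), C4 (geometry of the bicyclic ketal) and C2/C3 (final epoxidation). Rings form in the order B epoxide, A quinone, oxa-five ring plus dioxin ring, A epoxide.

Key step: step 13

Locants: unprimed = ketone (A) half, primed = carbinol (B) half; each half is numbered as a naphthalene with the phenol on C8/C8', chlorine on C7/C7', the inter-ring bond C5–C4' and the ketal carbon C4.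

Assumption: the sense of induction of the cinchona phase-transfer catalyst in step 6 cannot be assigned in advance; of the two pseudoenantiomeric salts, the one is used that delivers the (2S,3R)-epoxide.

**Route**

Step 1
Reactants: 1 5,8-dimethoxy-3,4-dihydronaphthalen-1(2H)-one
Product: 3 2-chloro-5,8-dimethoxynaphthalen-1-ol, via gem-dichloro ketone 2 (not isolated)
Conditions: NCS (2.3 equiv), TsOH·H2O (cat.), MeCN, 60 °C; then Li2CO3, DMF, 100 °C
Reagents that add atoms: N-chlorosuccinimide, O=C1CCC(=O)N1Cl
Why: Acid-catalysed α,α-dichlorination of the ketone followed by base-induced dehydrochlorination and tautomerization (aromatization of a 2,2-dihalotetralone) places chlorine ortho to the naphthol OH without any ortho/para ambiguity.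

Step 2
Reactants: 3 2-chloro-5,8-dimethoxynaphthalen-1-ol
Product: 4 4-bromo-2-chloro-5,8-dimethoxynaphthalen-1-ol
Conditions: NBS (1.0 equiv), MeCN, −30 °C, dark
Reagents that add atoms: N-bromosuccinimide, O=C1CCC(=O)N1Br
Why: Electrophilic aromatic bromination should go para to the free naphthol OH, the only open activated α-position, since the ortho site already carries chlorine.

Step 3
Reactants: 4 4-bromo-2-chloro-5,8-dimethoxynaphthalen-1-ol
Product: 5 [(4-bromo-2-chloro-5,8-dimethoxynaphthalen-1-yl)oxy](tert-butyl)dimethylsilane
Conditions: TBSOTf, 2,6-lutidine, CH2Cl2, 0 °C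
Reagents that add atoms: tert-butyldimethylsilyl triflate, CC(C)(C)[Si](C)(C)OS(=O)(=O)C(F)(F)F
Why: O-Silylation of the hindered naphthol gives an ether that tolerates halogen–lithium exchange (silicon is para to the future carbanion, so no silyl migration) and is removed later by fluoride.

Step 4
Reactants: 3 2-chloro-5,8-dimethoxynaphthalen-1-ol
Product: 6 2-chloro-5,8-dimethoxy-1-(methoxymethoxy)naphthalene
Conditions: MOMCl, i-Pr2NEt, CH2Cl2, 0 °C to rt
Reagents that add atoms: chloromethyl methyl ether, COCCl
Why: O-Alkylation to the MOM acetal gives a phenol protecting group that is stable to the basic methanol of the electrolysis and to the aqueous base of the phase-transfer epoxidation.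

Step 5
Reactants: 6 2-chloro-5,8-dimethoxy-1-(methoxymethoxy)naphthalene
Product: 8 7-chloro-4,4-dimethoxy-8-(methoxymethoxy)naphthalen-1(4H)-one, via quinone bisketal 7 (not isolated)
Conditions: Pt anode, undivided cell, 1% KOH in MeOH, 0 °C, constant current; then 5% aq. AcOH–acetone, 0 °C
Reagents that add atoms: methanol, CO; water, O
Why: Anodic methoxylation of the p-dimethoxy ring gives the quinone bisketal, and mild acid should hydrolyse only the ketal peri to the alkoxy-bearing ring carbon (o-alkoxybenzyl-type oxocarbenium, relief of peri strain); either monoketal regioisomer would lead to the same dione in step 7, so regiopurity matters only for the enantiomeric purity.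

Step 6
Reactants: 8 7-chloro-4,4-dimethoxy-8-(methoxymethoxy)naphthalen-1(4H)-one
Product: 9 (2S,3R)-7-chloro-2,3-epoxy-4,4-dimethoxy-8-(methoxymethoxy)-2,3-dihydronaphthalen-1(4H)-one
Conditions: t-BuOOH (70% aq.), N-benzylcinchonidinium or N-benzylcinchoninium chloride (10 mol%, the pseudoenantiomer that gives 9), 1 M NaOH, toluene, 0 °C
Reagents that add atoms: tert-butyl hydroperoxide, CC(C)(C)OO
Why: Weitz–Scheffer epoxidation of a quinone monoketal under chiral phase-transfer catalysis; the chiral ammonium/hydroperoxide ion pair differentiates the enantiotopic faces of the enone and sets C2' and C3' in one event, the only stereocentres made by catalysis.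

Step 7
Reactants: 9 (2S,3R)-7-chloro-2,3-epoxy-4,4-dimethoxy-8-(methoxymethoxy)-2,3-dihydronaphthalen-1(4H)-one
Product: 10 (2R,3S)-6-chloro-2,3-epoxy-5-hydroxy-2,3-dihydronaphthalene-1,4-dione
Conditions: TFA–H2O (9:1), CH2Cl2, 0 °C to rt
Reagents that add atoms: water, O
Why: Acid hydrolysis cleaves the dimethyl ketal and the MOM acetal together, while the epoxide, flanked by two carbonyl groups, is deactivated towards acid opening and has no epimerizable centre.

Step 8
Reactants: 10 (2R,3S)-6-chloro-2,3-epoxy-5-hydroxy-2,3-dihydronaphthalene-1,4-dione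
Product: 11 (2R,3S)-5-[(tert-butyldimethylsilyl)oxy]-6-chloro-2,3-epoxy-2,3-dihydronaphthalene-1,4-dione
Conditions: TBSOTf, 2,6-lutidine, CH2Cl2, −40 °C
Reagents that add atoms: tert-butyldimethylsilyl triflate, CC(C)(C)[Si](C)(C)OS(=O)(=O)C(F)(F)F
Why: O-Silylation of the chelated phenol installs a bulky, non-chelating group that shields the peri carbonyl C1' in the next step and keeps the B phenol masked until the A quinone exists.

Step 9
Reactants: 5 [(4-bromo-2-chloro-5,8-dimethoxynaphthalen-1-yl)oxy](tert-butyl)dimethylsilane; 11 (2R,3S)-5-[(tert-butyldimethylsilyl)oxy]-6-chloro-2,3-epoxy-2,3-dihydronaphthalene-1,4-dione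
Product: 12 tertiary carbinol ketone (aryl on C4', C4'–OH cis to the epoxide oxygen, C1'=O retained)
Conditions: 5, n-BuLi, THF, −78 °C; LaCl3·2LiCl; then 11, −78 °C; then H2O
Reagents that add atoms: none
Why: Bromine–lithium exchange and 1,2-addition of the aryllithium to a ketone; C4'=O should react because C1'=O is shielded and electronically deactivated by the peri silyloxy group, and the aryl group should enter anti to the epoxide oxygen, as in additions to epoxyquinone monoketals, so C4' is set with its hydroxyl cis to the epoxide.

Step 10
Reactants: 12 tertiary carbinol ketone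
Product: 13 diol (C1'–OH trans to the epoxide oxygen and cis to the naphthyl group)
Conditions: DIBAL-H (3 equiv), THF, −78 °C; aq. Rochelle salt
Reagents that add atoms: none
Why: Hydride reduction of an α,β-epoxy ketone; aluminium coordinated to the epoxide oxygen should deliver hydride on the epoxide face, and the opposite face is covered by the pseudoaxial naphthyl group on C4', so both effects set C1' with its hydroxyl trans to the epoxide.

Step 11
Reactants: 13 diol
Product: 14 hydroxy-quinone bis-silyl ether
Conditions: CAN (2.5 equiv), MeCN–H2O (4:1), −10 to 0 °C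
Reagents that add atoms: water, O
Why: Cerium(IV) oxidative demethylation of the p-dimethoxyarene gives the A-ring naphthoquinone; the silyl-masked, chlorinated B ring is far less oxidizable and should stay intact.

Step 12
Reactants: 14 hydroxy-quinone bis-silyl ether
Product: 15 open hydroxy-quinone bis-phenol
Conditions: HF·pyridine, pyridine, THF, 0 °C
Reagents that add atoms: none
Why: Fluoride cleavage of both aryl silyl ethers under buffered, non-basic conditions that leave the quinone and the epoxide untouched.

Step 13
Reactants: 15 open hydroxy-quinone bis-phenol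
Product: 17 hexacyclic bis-ketal enone (target without the A-ring epoxide), via lactol 16 (not isolated)
Conditions: PhI(OAc)2 (1.05 equiv, slow addition), (CF3)2CHOH, −20 to 0 °C
Reagents that add atoms: none
Why: Hypervalent-iodine phenol umpolung (oxidative phenolic C–O coupling, the reaction type of PIDA para-alkoxylations and oxidative spiroketalizations) is applied to a substrate whose only positioned nucleophile is a hemiketal hydroxyl: the tertiary C4'–OH adds reversibly to the peri quinone carbonyl C4 (5-exo-trig hemiketalization, oxa-five ring C4–C4a–C5–C4'–O) to give lactol 16, PIDA exchanges acetate for the B-ring phenol oxygen, and loss of PhI makes the para carbon C5' electrophilic. The lactol O–H then attacks C5' (6-exo-trig onto the quinoid C5'=C6' bond, closing the 1,3-dioxin ring C4–O–C5'–C4a'–C4'–O), and loss of H5' re-aromatizes the ring to the aryl ketal. The new stereocentre C4 is not chosen by the reagent: only the lactol epimer whose hydroxyl lies on the side of the B arene can reach C5', the epimers equilibrate through the open quinone, and the 2,8-dioxabicyclo[3.2.1]octane geometry ties its configuration to that of C4'. Site selectivity comes from the substrate: both ortho positions of the B phenol are blocked (C7'–Cl and the ring fusion C8a'), so only C5' can accept the nucleophile, and the A-ring phenol is a hydrogen-bonded peri-acyl phenol on a quinone and should not be oxidized at this temperature. Over-oxidation of the product hydroquinone mono-ether is held back by one equivalent of oxidant added slowly at low temperature in a medium without external nucleophile, since its para position is then fully substituted.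

Step 14
Reactants: 17 hexacyclic bis-ketal enone
Product: 18 CNP0289684.3
Conditions: 30% H2O2, K2CO3, THF–H2O, 0 °C
Reagents that add atoms: hydrogen peroxide, OO
Why: Weitz–Scheffer epoxidation of the quinone-monoketal enone; hydroperoxide should add to C3 anti to the pseudoaxial C4–O(aryl) bond, on the face not covered by the B arene, which sets C2 and C3 in one event with the epoxide cis to the five-ring oxygen, and the free peri phenol is tolerated as in the epoxidation of juglone.

**Compound list**

1 | 5,8-dimethoxy-3,4-dihydronaphthalen-1(2H)-one (5,8-dimethoxy-1-tetralone) | O=C1CCCc2c(OC)ccc(OC)c12 | starting material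
2 | 2,2-dichloro-5,8-dimethoxy-3,4-dihydronaphthalen-1(2H)-one | O=C1c2c(OC)ccc(OC)c2CCC1(Cl)Cl | intermediate (not isolated)
3 | 2-chloro-5,8-dimethoxynaphthalen-1-ol | Oc1c(Cl)ccc2c(OC)ccc(OC)c12 | intermediate
4 | 4-bromo-2-chloro-5,8-dimethoxynaphthalen-1-ol | Oc1c(Cl)cc(Br)c2c(OC)ccc(OC)c12 | intermediate
5 | [(4-bromo-2-chloro-5,8-dimethoxynaphthalen-1-yl)oxy](tert-butyl)dimethylsilane | COc1ccc(OC)c2c(O[Si](C)(C)C(C)(C)C)c(Cl)cc(Br)c12 | intermediate
6 | 2-chloro-5,8-dimethoxy-1-(methoxymethoxy)naphthalene | COCOc1c(Cl)ccc2c(OC)ccc(OC)c12 | intermediate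
7 | 6-chloro-1,1,4,4-tetramethoxy-5-(methoxymethoxy)-1,4-dihydronaphthalene (quinone bisketal) | COCOc1c(Cl)ccc2c1C(OC)(OC)C=CC2(OC)OC | intermediate (not isolated)
8 | 7-chloro-4,4-dimethoxy-8-(methoxymethoxy)naphthalen-1(4H)-one | COCOc1c(Cl)ccc2c1C(=O)C=CC2(OC)OC | intermediate
9 | (2S,3R)-7-chloro-2,3-epoxy-4,4-dimethoxy-8-(methoxymethoxy)-2,3-dihydronaphthalen-1(4H)-one | COC1(OC)c2ccc(Cl)c(OCOC)c2C(=O)[C@H]2O[C@@H]12 | intermediate
10 | (2R,3S)-6-chloro-2,3-epoxy-5-hydroxy-2,3-dihydronaphthalene-1,4-dione | O=C1c2ccc(Cl)c(O)c2C(=O)[C@H]2O[C@@H]12 | intermediate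
11 | (2R,3S)-5-[(tert-butyldimethylsilyl)oxy]-6-chloro-2,3-epoxy-2,3-dihydronaphthalene-1,4-dione | O=C1c2ccc(Cl)c(O[Si](C)(C)C(C)(C)C)c2C(=O)[C@H]2O[C@@H]12 | intermediate
12 | 4-[4-(tert-butyldimethylsilyloxy)-3-chloro-5,8-dimethoxynaphthalen-1-yl]-8-(tert-butyldimethylsilyloxy)-7-chloro-2,3-epoxy-4-hydroxy-3,4-dihydronaphthalen-1(2H)-one; 4-OH cis to the epoxide oxygen, absolute configuration as in the SMILES | COc1ccc(OC)c2c(O[Si](C)(C)C(C)(C)C)c(Cl)cc(c12)[C@]1(O)c2ccc(Cl)c(O[Si](C)(C)C(C)(C)C)c2C(=O)[C@H]2O[C@@H]12 | intermediate
13 | the 1,4-diol from 12: C1'–OH trans to the epoxide oxygen, C4'–OH cis to it, absolute configuration as in the SMILES | COc1ccc(OC)c2c(O[Si](C)(C)C(C)(C)C)c(Cl)cc(c12)[C@]1(O)c2ccc(Cl)c(O[Si](C)(C)C(C)(C)C)c2[C@H](O)[C@H]2O[C@@H]12 | intermediate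
14 | 8-(tert-butyldimethylsilyloxy)-7-chloro-1,4-naphthoquinone carrying on C5 the B unit of 13 (hydroxy-quinone bis-silyl ether) | O=C1C=CC(=O)c2c1c(O[Si](C)(C)C(C)(C)C)c(Cl)cc2[C@]1(O)c2ccc(Cl)c(O[Si](C)(C)C(C)(C)C)c2[C@H](O)[C@H]2O[C@@H]12 | intermediate
15 | 7-chloro-8-hydroxy-1,4-naphthoquinone carrying on C5 the 7'-chloro-2',3'-epoxy-1',4',8'-trihydroxy-tetralin-4'-yl unit (open hydroxy-quinone bis-phenol; 1'-OH trans and 4'-OH cis to the epoxide) | O=C1C=CC(=O)c2c1c(O)c(Cl)cc2[C@]1(O)c2ccc(Cl)c(O)c2[C@H](O)[C@H]2O[C@@H]12 | intermediate
16 | lactol of 15: five-membered hemiketal between C4 and the C4' oxygen, free hemiketal OH on C4 | O=C1c2c(O)c(Cl)cc3c2[C@](O)(O[C@]32c3ccc(Cl)c(O)c3[C@H](O)[C@@H]3[C@H]2O3)C=C1 | intermediate (not isolated)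
17 | hexacyclic bis-ketal enone: the target with a C2=C3 double bond in place of the A-ring epoxide | O=C1c2c(O)c(Cl)cc3c2[C@@]2(Oc4cc(Cl)c(O)c5c4[C@]3(O2)[C@@H]2O[C@@H]2[C@H]5O)C=C1 | intermediate
18 | CNP0289684.3 (A-ring epoxide cis to the five-ring oxygen, B-ring epoxide cis to the C4' oxygen and trans to the C1' hydroxyl) | O=C1c2c(O)c(Cl)cc3c2[C@@]2(Oc4cc(Cl)c(O)c5c4[C@]3(O2)[C@@H]2O[C@@H]2[C@H]5O)[C@@H]2O[C@H]12 | target

**Step count and risks**

Total steps: 14. Longest linear sequence: 12 steps (1, 4, 5, 6, 7, 8, 9, 10, 11, 12, 13, 14); the A-half branch (steps 2 and 3) joins at step 9.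

Three steps most likely to fail:

1. Step 13. What may go wrong: over-oxidation of the newly formed hydroquinone mono-ether, competing benzylic oxidation at C1', or capture of the oxidized phenol by adventitious water instead of the lactol hydroxyl. Fallback (changes the bond-forming logic to a conventional ketalization): it sets out from 15. Teuber oxidation with Fremy's salt (aq. KH2PO4–acetone) converts the B-ring phenol, which has a free para position, into the 5',8'-para-quinone, the bis-quinone F1. One equivalent of Na2S2O4 then reduces the more strongly oxidizing chlorobenzoquinone ring, giving the B-ring hydroquinone F2 with the juglone ring left at the quinone level. PPTS with 4 Å molecular sieves in CH2Cl2 closes both ketal bonds by dehydrative ketalization of C4=O with the C4' hydroxyl and the new C5' phenol, and the sequence comes back to the route at 17.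

2. Step 9. What may go wrong: attack at the wrong carbonyl (C1'), poor facial selectivity, or electron transfer to and ring-opening of the epoxy-dione by the aryllithium. Fallback (regiocontrol by charge instead of by a protecting group, addition before protection): it sets out from 10. The free phenol is deprotonated with NaH (1.0 equiv, THF, −78 °C), so that the peri phenoxide turns C1'=O into a vinylogous carboxylate and leaves C4'=O as the only electrophilic carbonyl. The aryllithium from 5 is then added to give the phenol adduct F3, and selective O-silylation of its phenol (TBSCl, imidazole, DMF) brings the sequence back to the route at 12.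

3. Step 6. What may go wrong: insufficient enantioface discrimination for this peri-substituted monoketal, and erosion of enantiomeric purity by any regioisomeric monoketal carried over from step 5. Fallback (auxiliary control with separable diastereomers instead of catalysis): it sets out from 8. Transketalization with one antipode of threo-hydrobenzoin (PPTS, benzene, reflux, removal of methanol) gives the threo-hydrobenzoin ketal F4. Nucleophilic epoxidation (t-BuOOH, DBU, CH2Cl2) under auxiliary control gives diastereomeric epoxides that are separated by crystallization or chromatography, the required one being the epoxy ketal F5 (the diol antipode is chosen so that it is the major one). Aqueous TFA then removes the auxiliary ketal and the MOM group, and the sequence comes back to the route at 10.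

**Further compounds**

F1 | step 13 | bis-quinone: 15 with the B ring oxidized to the 5',8'-para-quinone | O=C1C=CC(=O)c2c1c(O)c(Cl)cc2[C@]1(O)C2=C(C(=O)C(Cl)=CC2=O)[C@H](O)[C@H]2O[C@@H]12
F2 | step 13 | B-ring hydroquinone: the 5'-hydroxy analogue of 15 | O=C1C=CC(=O)c2c1c(O)c(Cl)cc2[C@]1(O)c2c(O)cc(Cl)c(O)c2[C@H](O)[C@H]2O[C@@H]12
F3 | step 9 | phenol adduct: 12 with a free 8'-OH in place of the 8'-silyl ether | COc1ccc(OC)c2c(O[Si](C)(C)C(C)(C)C)c(Cl)cc(c12)[C@]1(O)c2ccc(Cl)c(O)c2C(=O)[C@H]2O[C@@H]12
F4 | step 6 | threo-hydrobenzoin ketal of 7-chloro-8-(methoxymethoxy)-1,4-naphthoquinone at C4 (the structures of F4 and F5 do not show the hand of the diol) | O=C1C=CC2(OC(c3ccccc3)C(c3ccccc3)O2)c2ccc(Cl)c(OCOC)c12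
F5 | step 6 | (2S,3R)-2,3-epoxide of F4 | O=C1[C@H]2O[C@H]2C2(OC(c3ccccc3)C(c3ccccc3)O2)c2ccc(Cl)c(OCOC)c12
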